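Numbering used throughout: the C19 chain is counted from the pentyl terminus (C1–C5 pentyl, ring O1–C6–C7–C8–C9, carbinol C10, chain C11–C19 with the alkene at C18=C19). Compound numbers are those of the steps.

## The problem

The target is a C19 chain folded into one 2,3,5-trisubstituted tetrahydrofuran (O1–C6–C7–C8–C9). C6 carries pentyl, the C7 oxygen carries a laurate, and C9 carries the secondary carbinol C10 with the non-8-enyl chain. There are four stereocentres: C6 and C7 (both S, cis on the ring), C9 (R, trans to both) and C10 (R, threo to C9). The vicinal pair C6/C7 can be set together by reagent control in one C–C bond formation. Once held in a ring, that pair can direct the creation of C9, and the ring oxygen on C9 can in turn direct a hydride to a C10 carbonyl. The two secondary oxygens on C7 and C10 must be told apart, since one is acylated and the other stays free. The C18=C19 alkene rules out hydrogenation, hydroboration and metathesis once it is in place, and the ester rules out strong bases and nucleophiles at the end. The enabling feature is that O1 on C9 and the oxygen on C10 sit on adjacent carbons. This is exactly what remains when the ring oxygen of a six-membered enol ether O1–C10=C9 moves from C10 to C9, and that six-membered ring is reachable from a δ-lactone.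

## Retrosynthesis

**Target 19 to keto ester 18.** The last bond made is C10–H, so 19 is read as the reduction product of ketone 18. The neighbouring endgames are acylation of a C7,C10-diol and removal of a protecting group from the C10 oxygen. The first cannot distinguish two secondary hydroxyls and the second costs two extra steps. With C10 at the ketone level, the oxygen that must stay free is masked by its own oxidation state while the laurate is attached. 18 has one stereocentre fewer. The forward reduction must deliver hydride anti to the C9–O1 bond (Felkin–Anh, threo) and must spare the ester and the alkene.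

**Keto ester 18 to hydroxy ketone 16 and lauric acid 17; 16 to acetal 14.** Cutting the acyl C–O bond removes twelve carbons as commercial 17. The C7 hydroxyl of 16 is the only hydroxyl in the molecule, so the esterification needs no selectivity. The methoxymethyl group of 14 is the one the C7 oxygen carries from the first step. Its removal must leave the ketone and the epimerisable C9 alone.

**Ketone 14 to enol ether 12 (key disconnection).** The O1–C9 bond is cut and O1 is reconnected to C10, which turns the 2-acyltetrahydrofuran into the six-membered enol ether 12. The usual cuts of a tetrahydrofuran are etherifications at O1–C6 or O1–C9 of an open chain. Against these, the chosen cut has three advantages: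
- C6 and C7 stay in a ring while C9 is created, so they can control it.
- C10 is delivered directly at the ketone level wanted above.
- The precursor leads back to a δ-lactone, an easy ring to make.

12 has no C9 stereocentre and one oxygen fewer. The forward step is oxidation by a trivalent iodine reagent with a 1,2-shift of the ring oxygen, passing through ketal 13. It must attack C9 anti to the C7 ether, prefer the enol ether to the terminal alkene, and leave the acetal on C7 in place.

**Enol ether 12 to ketene acetal phosphate 9 and bromide 10.** The C10–C11 bond is cut between the sp2 carbon of the enol ether and the chain. This splits off nine carbons with the alkene as commercial 10, used as its Grignard reagent 11. It also means the alkene enters only after all hydrogenation and metathesis chemistry is finished. The forward coupling must be faster than attack of 11 at phosphorus.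

**Phosphate 9 to lactone 8, enoate 7, acrylate 6 and alcohol 5.** 9 is the O-phosphorylated enolate of δ-lactone 8. 8 is the hydrogenation product of unsaturated lactone 7. The C8=C9 bond of 7 is cut by ring-closing metathesis to acrylate 6, and the acyl C–O bond of 6 leads to alcohol 5. A direct lactonisation would need a separate C8–C10 homologation, whereas the acrylate supplies C9 and C10 in one acylation. No stereocentre is made or endangered in these four steps.

**Alcohol 5 to hexanal 1 and allyl ether 2.** The C6–C7 bond is cut. Its formation by addition of the γ-alkoxyallylborane 3 (made from 2) to 1, via borinate 4, creates both stereocentres at once, syn from the Z geometry of 3 and absolute from the chiral boron ligands. It also brings the C7 oxygen already protected. Both starting materials are commercial.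

## Roads not taken

**Alternative 1:** The cut is O1–C6 and C4–C5, with a temporary acyl bond from the C7 oxygen to C4.
- Forward key step: diene diol A1 is treated with catalytic PdCl2 and a copper reoxidant under CO. The C9 hydroxyl adds to C6 of the alkene activated by divalent palladium, CO inserts at C5, and the C7 hydroxyl closes the lactone to give the cis-fused bicycle A2.
- Merits: the cis relation of C6 and C7 is enforced by the ring fusion and is not a matter of facial preference. The C7 and C10 oxygens emerge differentiated, as lactone and as 4-methoxybenzyl ether.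
- Weak points: A2 ends at C4, so the lactone must be reduced, olefinated with a three-carbon ylide and saturated to give the pentyl group. That saturation cannot be done in the presence of C18=C19, so the terminal alkene must be carried masked or installed afterwards. The oxidative conditions also expose that second terminal alkene to Wacker-type oxidation.
- Comparison: in ring stereocontrol this road is at least as secure as the chosen one. The chosen plan offsets this with a complete carbon chain before the ring is contracted and an endgame of three steps.

**Alternative 2:** The cut is O1–C6 together with the C7–O bond of the ester.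
- Forward key step: I2 activates the E alkene of homoallylic alcohol A3 and the C9 hydroxyl closes in a 5-endo mode to the iodotetrahydrofuran A4, with iodine trans to pentyl. The cesium salt of 17 is then meant to displace iodide with inversion.
- Merits: the anti addition is stereospecific, the laurate is introduced without any protecting group on C7, and the sequence would be the shortest of all.
- Weak points: the displacement takes place at a secondary ring carbon that is β to the ring oxygen and flanked by the pentyl-bearing C6, with the nucleophile entering cis to pentyl. Elimination to dihydrofurans should compete strongly with a weakly nucleophilic carboxylate. The 2,5-trans outcome of the 5-endo closure is also substrate dependent.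
- Comparison: this road is better in step count. The chosen plan avoids any substitution at C7, because the C7 oxygen arrives with its final configuration in the first step.

**Alternative 3:** The cut is O1–C9 and C10–O.
- Forward key step: the C6 hydroxyl of the E alkenol A5 forms a perrhenate ester with Re2O7. The heptavalent rhenium ester adds two oxygens syn across C9=C10 and gives the 2,5-trans tetrahydrofuran carbinol A6.
- Merits: C9 and C10 are set in one stereospecific event from alkene geometry, with no ketone reduction and no reliance on the face selectivity of an external electrophile. In stereochemical certainty at C9 and C10 this road is better than the chosen one.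
- Weak points: A6 has a free C10 hydroxyl and a protected C7 oxygen, so silylation, acetal cleavage, acylation and desilylation must follow. The strongly Lewis acidic rhenium oxide threatens the methoxymethyl ether. The trans selectivity is less well charted for alcohols with an adjacent alkoxy group. A5 needs a stereodefined E alkene one carbon removed from the syn-diol unit, which lengthens its preparation.
- Comparison: the chosen plan accepts a less certain step at C9. In return it offers a shorter overall sequence, cheap reagents, and a C10 ketone that acts as its own protecting group.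

Key step: step 7

Assumption: the facial preference of the diisopinocampheylborane allyl reagent derived from (−)-α-pinene, which adds to the Re face of an unbranched aliphatic aldehyde, is taken to hold for the (Z)-γ-(methoxymethoxy)allyl reagent 3.

## Route

Step 1
Reactants: 1 hexanal; 2 allyl methoxymethyl ether
Product: 5 (3S,4S)-3-(methoxymethoxy)non-1-en-4-ol, via (Z)-[3-(methoxymethoxy)allyl]diisopinocampheylborane 3 (not isolated), via (3S,4S)-3-(methoxymethoxy)non-1-en-4-yl diisopinocampheylborinate 4 (not isolated)
Conditions: 2, s-BuLi, THF, −78 °C; (+)-Ipc2BOMe; BF3·OEt2; then 1, −78 °C; NaOH, H2O2, 0 °C → rt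
Reagents that add atoms: (+)-B-methoxydiisopinocampheylborane, COB([C@H]1C[C@H]2C[C@@H]([C@@H]1C)C2(C)C)[C@H]1C[C@H]2C[C@@H]([C@@H]1C)C2(C)C (boron and isopinocampheyl groups of 3 and 4 only; none of its atoms remain in 5)
Why: Asymmetric (Z)-γ-alkoxyallylboration (Brown allylboration): kinetic lithiation of 2 gives the chelated Z alkoxyallyl anion, which is transferred to boron as 3; addition to 1 through a closed chair (Zimmerman–Traxler) transition state turns the Z geometry into the syn C6/C7 relation, and the isopinocampheyl groups from (−)-α-pinene direct attack to the Re face of the aldehyde, which corresponds to 6S,7S.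

Step 2
Reactants: 5 (3S,4S)-3-(methoxymethoxy)non-1-en-4-ol
Product: 6 (3S,4S)-3-(methoxymethoxy)non-1-en-4-yl acrylate
Conditions: acryloyl chloride, Et3N, DMAP (cat.), CH2Cl2, 0 °C
Reagents that add atoms: acryloyl chloride, C=CC(=O)Cl
Why: O-acylation of a secondary alcohol with an acid chloride under amine base and nucleophilic catalysis; the C–O bond at C6 is not broken, so both stereocentres are untouched.

Step 3
Reactants: 6 (3S,4S)-3-(methoxymethoxy)non-1-en-4-yl acrylate
Product: 7 (5S,6S)-5-(methoxymethoxy)-6-pentyl-5,6-dihydro-2H-pyran-2-one
Conditions: second-generation Grubbs catalyst RuCl2(=CHPh)(H2IMes)(PCy3) (5 mol%), CH2Cl2 (dilute), 40 °C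
Reagents that add atoms: none
Why: Ring-closing metathesis of an acrylate with an allylic ether alkene to a six-membered α,β-unsaturated lactone, driven by loss of ethylene; the N-heterocyclic carbene catalyst is the established choice for electron-poor acrylates, and no other alkene is present yet.

Step 4
Reactants: 7 (5S,6S)-5-(methoxymethoxy)-6-pentyl-5,6-dihydro-2H-pyran-2-one
Product: 8 (5S,6S)-5-(methoxymethoxy)-6-pentyltetrahydro-2H-pyran-2-one
Conditions: H2 (1 atm), Pd/C, EtOAc, rt
Reagents that add atoms: none
Why: Heterogeneous catalytic hydrogenation of the conjugated C8=C9 bond; lactone and acetal are inert under neutral conditions, and the step is placed before the terminal alkene enters the molecule.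

Step 5
Reactants: 8 (5S,6S)-5-(methoxymethoxy)-6-pentyltetrahydro-2H-pyran-2-one
Product: 9 diphenyl (2S,3S)-3-(methoxymethoxy)-2-pentyl-3,4-dihydro-2H-pyran-6-yl phosphate
Conditions: KN(SiMe3)2, (PhO)2P(O)Cl, HMPA, THF, −78 °C
Reagents that add atoms: diphenyl chlorophosphate, O=P(Cl)(Oc1ccccc1)Oc1ccccc1
Why: Ketene acetal phosphate formation: the potassium enolate of the δ-lactone is trapped on oxygen by the chlorophosphate present in the flask; only C9 bears α-hydrogens, and the C7 ether is γ to the carbonyl and cannot be eliminated.

Step 6
Reactants: 9 diphenyl (2S,3S)-3-(methoxymethoxy)-2-pentyl-3,4-dihydro-2H-pyran-6-yl phosphate; 10 9-bromonon-1-ene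
Product: 12 (2S,3S)-3-(methoxymethoxy)-6-(non-8-en-1-yl)-2-pentyl-3,4-dihydro-2H-pyran, via non-8-en-1-ylmagnesium bromide 11 (not isolated)
Conditions: 10, Mg, THF, rt; then 9, Fe(acac)3 (5 mol%), THF/NMP, −30 → 0 °C; work-up and chromatography on Et3N-deactivated silica
Reagents that add atoms: magnesium, [Mg] (in 11 only)
Why: Iron-catalysed Kumada-type cross-coupling of an alkyl Grignard reagent with an enol (ketene acetal) phosphate forms the sp2–sp3 bond C10–C11; the coupling is fast at low temperature, tolerates β-hydrogens and the remote alkene of 11, and does not involve C6 or C7.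

Step 7
Reactants: 12 (2S,3S)-3-(methoxymethoxy)-6-(non-8-en-1-yl)-2-pentyl-3,4-dihydro-2H-pyran
Product: 14 1-[(2R,4S,5S)-4-(methoxymethoxy)-5-pentyltetrahydrofuran-2-yl]dec-9-en-1-one, via (2S,3S,5R)-5-(1,1-dimethoxydec-9-en-1-yl)-3-(methoxymethoxy)-2-pentyltetrahydrofuran 13 (not isolated)
Conditions: PhI(OH)OTs (1.05 equiv), MeOH, −20 → 0 °C; then H2O, rt; NaHCO3
Reagents that add atoms: methanol, CO (the two methoxy groups of 13 only); water, O (carbonyl oxygen of 14)
Why: Oxidative ring contraction of a cyclic enol ether by a trivalent iodine reagent; the closest known cases are the conversions of glycals and other dihydropyrans into 2,5-anhydro aldehyde acetals with PhI(OH)OTs or Tl(NO3)3, extended here only by the alkyl group on the enol ether carbon, so that C10 emerges as a ketone. The electrophilic iodine adds to C9, the nucleophilic β-carbon of the enol ether, and methanol caps the oxocarbenium carbon C10. In the chair of this adduct with pentyl equatorial and the C7 ether axial, a C9–I bond trans to the C7 ether is equatorial and therefore antiperiplanar to the ring bond O1–C10; O1 then shifts from C10 to C9 with expulsion of iodobenzene, the methoxy group stabilising the cation left at C10. The tetrahydrofuran ring thus closes by a 1,2-shift through a bridged oxonium ion, formally a 3-exo-tet displacement at C9, with inversion. The cation at C10 is trapped as ketal 13, which the added water and the TsOH already present hydrolyse to ketone 14. C9 is the only new stereocentre: its configuration follows from attack of iodine anti to the pseudoaxial C7 ether of the half-chair (pentyl pseudoequatorial) and from the stereospecific shift, which leaves C10 on the face where iodine stood, trans to pentyl and to the C7 ether (9R); the adduct of syn attack could align its C9–I bond with O1–C10 only in the chair with pentyl axial, so addition and shift are biased in the same sense. The step needs chemoselectivity for the enol ether over the C18=C19 alkene, secured by the far higher nucleophilicity of the enol ether and one equivalent of oxidant at low temperature, and it needs the methoxymethyl ether to outlast one equivalent of TsOH, which the short reaction time at or below 0 °C and the bicarbonate quench should allow.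

Step 8
Reactants: 14 1-[(2R,4S,5S)-4-(methoxymethoxy)-5-pentyltetrahydrofuran-2-yl]dec-9-en-1-one
Product: 16 1-[(2R,4S,5S)-4-hydroxy-5-pentyltetrahydrofuran-2-yl]dec-9-en-1-one, via 1-[(2R,4S,5S)-4-(bromomethoxy)-5-pentyltetrahydrofuran-2-yl]dec-9-en-1-one 15 (not isolated)
Conditions: Me2BBr, CH2Cl2, −78 °C; then THF, sat. aq. NaHCO3, 0 °C
Reagents that add atoms: bromodimethylborane, CB(C)Br (bromine of 15 only)
Why: Lewis acid cleavage of a methoxymethyl ether with a dialkylboron bromide: boron binds the acetal, bromide gives the bromomethyl ether 15, and bicarbonate work-up hydrolyses it to the alcohol; at −78 °C ketones, cyclic ethers and alkenes do not react, and the aprotic medium avoids enolisation towards C9.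

Step 9
Reactants: 16 1-[(2R,4S,5S)-4-hydroxy-5-pentyltetrahydrofuran-2-yl]dec-9-en-1-one; 17 lauric acid
Product: 18 (2S,3S,5R)-5-(dec-9-enoyl)-2-pentyltetrahydrofuran-3-yl dodecanoate
Conditions: DCC, DMAP (cat.), CH2Cl2, 0 °C → rt
Reagents that add atoms: none
Why: Steglich esterification of the only hydroxyl in the molecule; the C7–O bond is retained, the C10 ketone needs no protection, and the trans relation of C7–O and the C9 acyl group excludes hemiketal formation.

Step 10
Reactants: 18 (2S,3S,5R)-5-(dec-9-enoyl)-2-pentyltetrahydrofuran-3-yl dodecanoate
Product: 19 (2S,3S,5R)-5-[(1R)-1-hydroxydec-9-en-1-yl]-2-pentyltetrahydrofuran-3-yl dodecanoate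
Conditions: LiBH(s-Bu)3 (1.2 equiv), THF, −78 °C; then pH 7 buffer, H2O2, 0 °C
Reagents that add atoms: none
Why: Felkin–Anh controlled reduction of an α-alkoxy ketone by a bulky, non-chelating trialkylborohydride: hydride adds anti to the C9–O1 bond and gives the threo (9R,10R) alcohol; at −78 °C the ketone is reduced much faster than the secondary ester, and the buffered work-up leaves ester and alkene intact.

## Compound list

1 | hexanal | CCCCCC=O | starting material
2 | allyl methoxymethyl ether (3-(methoxymethoxy)prop-1-ene) | C=CCOCOC | starting material
3 | (Z)-[3-(methoxymethoxy)allyl]diisopinocampheylborane; both isopinocampheyl groups configured as in (+)-isopinocampheol, boron in place of hydroxyl | COCO/C=C\CB([C@H]1C[C@H]2C[C@@H]([C@@H]1C)C2(C)C)[C@H]1C[C@H]2C[C@@H]([C@@H]1C)C2(C)C | intermediate (not isolated)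
4 | (3S,4S)-3-(methoxymethoxy)non-1-en-4-yl diisopinocampheylborinate | C=C[C@H](OCOC)[C@@H](OB([C@H]1C[C@H]2C[C@@H]([C@@H]1C)C2(C)C)[C@H]1C[C@H]2C[C@@H]([C@@H]1C)C2(C)C)CCCCC | intermediate (not isolated)
5 | (3S,4S)-3-(methoxymethoxy)non-1-en-4-ol | C=C[C@H](OCOC)[C@@H](O)CCCCC | intermediate
6 | (3S,4S)-3-(methoxymethoxy)non-1-en-4-yl acrylate | C=C[C@H](OCOC)[C@@H](OC(=O)C=C)CCCCC | intermediate
7 | (5S,6S)-5-(methoxymethoxy)-6-pentyl-5,6-dihydro-2H-pyran-2-one | O=C1C=C[C@H](OCOC)[C@H](CCCCC)O1 | intermediate
8 | (5S,6S)-5-(methoxymethoxy)-6-pentyltetrahydro-2H-pyran-2-one | O=C1CC[C@H](OCOC)[C@H](CCCCC)O1 | intermediate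
9 | diphenyl (2S,3S)-3-(methoxymethoxy)-2-pentyl-3,4-dihydro-2H-pyran-6-yl phosphate | O=P(Oc1ccccc1)(Oc1ccccc1)OC1=CC[C@H](OCOC)[C@H](CCCCC)O1 | intermediate
10 | 9-bromonon-1-ene | C=CCCCCCCCBr | starting material
11 | non-8-en-1-ylmagnesium bromide | C=CCCCCCCC[Mg]Br | intermediate (not isolated)
12 | (2S,3S)-3-(methoxymethoxy)-6-(non-8-en-1-yl)-2-pentyl-3,4-dihydro-2H-pyran | C=CCCCCCCCC1=CC[C@H](OCOC)[C@H](CCCCC)O1 | intermediate
13 | (2S,3S,5R)-5-(1,1-dimethoxydec-9-en-1-yl)-3-(methoxymethoxy)-2-pentyltetrahydrofuran | C=CCCCCCCCC(OC)(OC)[C@H]1C[C@H](OCOC)[C@H](CCCCC)O1 | intermediate (not isolated)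
14 | 1-[(2R,4S,5S)-4-(methoxymethoxy)-5-pentyltetrahydrofuran-2-yl]dec-9-en-1-one | C=CCCCCCCCC(=O)[C@H]1C[C@H](OCOC)[C@H](CCCCC)O1 | intermediate
15 | 1-[(2R,4S,5S)-4-(bromomethoxy)-5-pentyltetrahydrofuran-2-yl]dec-9-en-1-one | C=CCCCCCCCC(=O)[C@H]1C[C@H](OCBr)[C@H](CCCCC)O1 | intermediate (not isolated)
16 | 1-[(2R,4S,5S)-4-hydroxy-5-pentyltetrahydrofuran-2-yl]dec-9-en-1-one | C=CCCCCCCCC(=O)[C@H]1C[C@H](O)[C@H](CCCCC)O1 | intermediate
17 | lauric acid (dodecanoic acid) | CCCCCCCCCCCC(=O)O | starting material
18 | (2S,3S,5R)-5-(dec-9-enoyl)-2-pentyltetrahydrofuran-3-yl dodecanoate | C=CCCCCCCCC(=O)[C@H]1C[C@H](OC(=O)CCCCCCCCCCC)[C@H](CCCCC)O1 | intermediate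
19 | (2S,3S,5R)-5-[(1R)-1-hydroxydec-9-en-1-yl]-2-pentyltetrahydrofuran-3-yl dodecanoate; chain numbering (6S,7S,9R,10R) | C=CCCCCCCC[C@@H](O)[C@H]1C[C@H](OC(=O)CCCCCCCCCCC)[C@H](CCCCC)O1 | target

## Step count and risks

Total: 10 steps. Longest linear sequence: 10 steps, from 1 (or 2) to 19. Bromide 10 and acid 17 enter as single-step inputs, and reagents 3 and 11 are made in the flask within steps 1 and 6.

**Step 7 (key step).** Two things are most likely to go wrong. The first is insufficient face selectivity of the iodine attack at C9, because the directing ether sits on C7, one carbon removed from the allylic position. The second is acid-catalysed addition of methanol to the enol ether, which would consume the nucleophile before it is oxidised; partial loss of the methoxymethyl group by the liberated TsOH is a lesser concern. The fallback separates oxidation from rearrangement and uses only neutral or buffered reagents. It sets out from 12 and returns at 14.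
- Oxidation of 12 with dimethyldioxirane in acetone–methanol at low temperature, with methanolysis in the same flask, should give (3S,5S,6S)-2-methoxy-5-(methoxymethoxy)-2-(non-8-en-1-yl)-6-pentyltetrahydro-2H-pyran-3-ol F1 as a mixture at the ketal carbon. The configuration at C9 can be checked at this stage.
- Triflation (Tf2O, pyridine, CH2Cl2, −20 °C) gives (3S,5S,6S)-2-methoxy-5-(methoxymethoxy)-2-(non-8-en-1-yl)-6-pentyltetrahydro-2H-pyran-3-yl trifluoromethanesulfonate F2.
- Warming F2 in wet acetonitrile with 2,6-lutidine should bring about the ring-oxygen shift with inversion at C9 and release 14. This is the contraction known from pyranoside 2-O-triflates, which give 2,5-anhydro sugars. The leaving group is equatorial and antiperiplanar to O1–C10, as in the key step.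

**Step 6.** The most likely failure is attack of the Grignard reagent at phosphorus, which cleaves the P–O bond and returns the lactone enolate, together with homocoupling of 11 if the iron-catalysed coupling of this electron-rich phosphate is slow. The fallback changes both the nucleophile and the catalytic manifold. It sets out from 9 and 10 and returns at 12. Bromide 10 is converted with zinc dust and LiCl in THF into non-8-en-1-ylzinc bromide F3, which does not attack phosphorus. F3 is coupled with 9 under Pd(PPh3)4 catalysis in THF at 50 °C. This is a Negishi coupling through oxidative addition of zerovalent palladium into the C–O bond, a known reaction of lactone-derived ketene acetal phosphates.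

**Step 8.** The most likely failure is epimerisation at C9 through Lewis acid assisted enolisation of the α-alkoxy ketone, or incomplete acetal cleavage at the temperature needed to keep the tetrahydrofuran intact. The fallback removes the ketone before the acetal is cleaved. It sets out from 14 and returns at 19.
- Reduction of 14 with LiBH(s-Bu)3 at −78 °C gives (1R)-1-[(2R,4S,5S)-4-(methoxymethoxy)-5-pentyltetrahydrofuran-2-yl]dec-9-en-1-ol F4 (the same alcohol as A6).
- Silylation (TBDPSCl, imidazole, DMF) gives tert-butyl({(1R)-1-[(2R,4S,5S)-4-(methoxymethoxy)-5-pentyltetrahydrofuran-2-yl]dec-9-en-1-yl}oxy)diphenylsilane F5.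
- Acetal cleavage with Me2BBr at −78 °C gives (2S,3S,5R)-5-[(1R)-1-(tert-butyldiphenylsilyloxy)dec-9-en-1-yl]-2-pentyltetrahydrofuran-3-ol F6.
- Esterification with 17 (DCC, DMAP) gives (2S,3S,5R)-5-[(1R)-1-(tert-butyldiphenylsilyloxy)dec-9-en-1-yl]-2-pentyltetrahydrofuran-3-yl dodecanoate F7.
- Desilylation with TBAF buffered by AcOH in THF gives 19.

This costs two more steps, but no epimerisable centre is present during the acetal cleavage.

**Step 10.** The most likely failure is erosion of the Felkin–Anh preference, since the two carbonyl substituents differ mainly through the polar C9–O1 bond, or slow competing attack of the hydride on the laurate. The fallback replaces substrate control by catalyst control. It sets out from 18 and returns at 19 without new intermediates. A Corey–Bakshi–Shibata reduction with the 2-methyl-oxazaborolidine of the appropriate hand and catecholborane in toluene at −78 °C should deliver 10R on the usual large/small model, with the ring carbon as the large group. Catecholborane reduces neither esters nor alkenes at that temperature.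

## Further compounds

F1 | step 7 | (3S,5S,6S)-2-methoxy-5-(methoxymethoxy)-2-(non-8-en-1-yl)-6-pentyltetrahydro-2H-pyran-3-ol (mixture at C2) | C=CCCCCCCCC1(OC)[C@@H](O)C[C@H](OCOC)[C@H](CCCCC)O1
F2 | step 7 | (3S,5S,6S)-2-methoxy-5-(methoxymethoxy)-2-(non-8-en-1-yl)-6-pentyltetrahydro-2H-pyran-3-yl trifluoromethanesulfonate (mixture at C2) | C=CCCCCCCCC1(OC)[C@@H](OS(=O)(=O)C(F)(F)F)C[C@H](OCOC)[C@H](CCCCC)O1
F3 | step 6 | non-8-en-1-ylzinc bromide | C=CCCCCCCC[Zn]Br
F4 | step 8 | (1R)-1-[(2R,4S,5S)-4-(methoxymethoxy)-5-pentyltetrahydrofuran-2-yl]dec-9-en-1-ol | C=CCCCCCCC[C@@H](O)[C@H]1C[C@H](OCOC)[C@H](CCCCC)O1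
F5 | step 8 | tert-butyl({(1R)-1-[(2R,4S,5S)-4-(methoxymethoxy)-5-pentyltetrahydrofuran-2-yl]dec-9-en-1-yl}oxy)diphenylsilane | C=CCCCCCCC[C@@H](O[Si](c1ccccc1)(c1ccccc1)C(C)(C)C)[C@H]1C[C@H](OCOC)[C@H](CCCCC)O1
F6 | step 8 | (2S,3S,5R)-5-[(1R)-1-(tert-butyldiphenylsilyloxy)dec-9-en-1-yl]-2-pentyltetrahydrofuran-3-ol | C=CCCCCCCC[C@@H](O[Si](c1ccccc1)(c1ccccc1)C(C)(C)C)[C@H]1C[C@H](O)[C@H](CCCCC)O1
F7 | step 8 | (2S,3S,5R)-5-[(1R)-1-(tert-butyldiphenylsilyloxy)dec-9-en-1-yl]-2-pentyltetrahydrofuran-3-yl dodecanoate | C=CCCCCCCC[C@@H](O[Si](c1ccccc1)(c1ccccc1)C(C)(C)C)[C@H]1C[C@H](OC(=O)CCCCCCCCCCC)[C@H](CCCCC)O1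
F0 | step 10 | none | none
A1 | alternative 1 | (3S,5R,6R)-6-[(4-methoxybenzyl)oxy]pentadeca-1,14-diene-3,5-diol | C=C[C@@H](O)C[C@@H](O)[C@H](OCc1ccc(OC)cc1)CCCCCCCC=C
A2 | alternative 1 | cis-fused 5-[(1R)-1-(4-methoxybenzyloxy)dec-9-enyl]tetrahydrofuro[3,2-b]furan-2(3H)-one, ring carbons configured as C6, C7 and C9 of the target | C=CCCCCCCC[C@@H](OCc1ccc(OC)cc1)[C@H]1C[C@@H]2OC(=O)C[C@@H]2O1
A3 | alternative 2 | (6E,9R,10R)-10-(tert-butyldiphenylsilyloxy)nonadeca-6,18-dien-9-ol | CCCCC/C=C/C[C@@H](O)[C@H](O[Si](c1ccccc1)(c1ccccc1)C(C)(C)C)CCCCCCCC=C
A4 | alternative 2 | (6S,7R,9R,10R)-10-(tert-butyldiphenylsilyloxy)-6,9-epoxy-7-iodononadec-18-ene | C=CCCCCCCC[C@@H](O[Si](c1ccccc1)(c1ccccc1)C(C)(C)C)[C@H]1C[C@@H](I)[C@H](CCCCC)O1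
A5 | alternative 3 | (6S,7S,9E)-7-(methoxymethoxy)nonadeca-9,18-dien-6-ol | CCCCC[C@H](O)[C@@H](OCOC)C/C=C/CCCCCCCC=C
A6 | alternative 3 | (6S,7S,9R,10R)-6,9-epoxy-7-(methoxymethoxy)nonadec-18-en-10-ol | C=CCCCCCCC[C@@H](O)[C@H]1C[C@H](OCOC)[C@H](CCCCC)O1
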